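## Retrosynthetic overview
1. The target is a (2S)-5,7,3′,5′-tetrahydroxy-6,8-diprenylflavanone. The pyranone ring is closed last: the C2–O1 bond is made by intramolecular Mitsunobu displacement, with inversion, of an (R)-benzylic alcohol by an ortho-phenol.
2. That β-hydroxy ketone comes from the Weinreb amide of an (R)-β-silyloxy acid plus the aryllithium of 2,4-diprenylphloroglucinol tris-MOM ether.
3. The only stereocenter is set by a ketoreductase (KRED, an oxidoreductase) reducing a B-ring β-ketoester to the (R)-alcohol. The B ring is built from 3,5-dihydroxybenzoic acid.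
4. The A ring is built from phloroglucinol by tris-MOM protection and two directed ortho-lithiation/prenylations.
5. Rings are formed in this order: B ring (present from the start), A ring with both prenyls, then the pyranone ring.

Assumptions (one line): the target is (2S) (I derived this from the SMILES), and an (R)-selective KRED active on the bis-silyloxyaryl β-ketoester can be found by panel screening.

## Route

**Step 1**
Reactants: **1** 3,5-dihydroxybenzoic acid
Product: **2** 3,5-bis(tert-butyldimethylsilyloxy)benzoic acid
Conditions: TBSCl (3.5 equiv), imidazole, DMF, rt, 16 h; then AcOH/THF/H2O (3:1:1), rt, 1 h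
Reagents that add atoms: TBSCl, CC(C)(C)[Si](C)(C)Cl
Why: Phenols and the acid are all silylated, and the labile silyl ester is then hydrolysed, leaving the two aryl TBS ethers as protection that survives the later Lewis-acid and fluoride-free steps.

**Step 2**
Reactants: **2**
Product: **3** methyl 3-[3,5-bis(TBSO)phenyl]-3-oxopropanoate
Conditions: CDI, THF, rt; then MeO2CCH2CO2K, MgCl2, Et3N, THF, 50 °C
Reagents that add atoms: potassium methyl malonate, COC(=O)CC(=O)[O-].[K+] (CDI is lost as imidazole and CO2)
Why: Masamune–Brooks/Rathke acylation of a magnesium malonate half-ester by the acyl imidazolide, with spontaneous decarboxylation, gives the β-ketoester under non-basic conditions that keep the aryl silyl ethers intact.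

**Step 3**
Reactants: **3**
Product: **4** methyl (R)-3-[3,5-bis(TBSO)phenyl]-3-hydroxypropanoate
Conditions: (R)-selective KRED, NADP+ (cat.), i-PrOH (20% v/v, hydride source and co-solvent), KPi buffer pH 7, 30 °C, 24 h
Reagents that add atoms: none (only H2 equivalents are transferred)
Why: Enzymatic asymmetric ketone reduction delivers hydride to one face of the ketone in the enzyme pocket, which sets the sole stereocenter as (R); it is a mild, neutral reduction with no retro-aldol or elimination.

**Step 4**
Reactants: **4**
Product: **5** methyl (R)-3-[3,5-bis(TBSO)phenyl]-3-(triethylsilyloxy)propanoate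
Conditions: TESCl, imidazole, DMF, 0 °C → rt
Reagents that add atoms: TESCl, CC[Si](Cl)(CC)CC
Why: The free secondary alcohol is capped with a TES group that can later be removed selectively; the stereocenter is not involved.

**Step 5**
Reactants: **5**
Product: **6** (R)-N-methoxy-N-methyl-3-[3,5-bis(TBSO)phenyl]-3-(TESO)propanamide
Conditions: MeNHOMe·HCl, i-PrMgCl (3 equiv), THF, −20 → 0 °C
Reagents that add atoms: N,O-dimethylhydroxylamine hydrochloride, CONC.Cl
Why: Grignard-mediated aminolysis of the ester (Williams Weinreb amide formation) gives an acylating agent that stops at the ketone stage; the stereocenter is untouched.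

**Step 6**
Reactants: **7** phloroglucinol
Product: **8** 1,3,5-tris(methoxymethoxy)benzene
Conditions: NaH, MOMCl, THF/DMF, 0 °C → rt
Reagents that add atoms: MOMCl, COCCl
Why: O-Alkylation of the phenoxides gives MOM ethers, which are strong directing groups for ortho-lithiation.

**Step 7**
Reactants: **8**
Product: **9** 2-prenyl-1,3,5-tris(MOMO)benzene
Conditions: n-BuLi, TMEDA, THF, 0 °C; then prenyl bromide, CuI (10 mol %), −78 °C → rt
Reagents that add atoms: prenyl bromide, CC(C)=CCBr
Why: Directed ortho-metalation at the carbon flanked by two OMOM groups, followed by Cu-catalysed SN2 alkylation, installs the linear 3-methylbut-2-enyl group.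

**Step 8**
Reactants: **9**
Product: **10** 2,4-diprenyl-1,3,5-tris(MOMO)benzene
Conditions: n-BuLi, TMEDA, THF, 0 °C; then prenyl bromide, CuI (10 mol %), −78 °C → rt
Reagents that add atoms: prenyl bromide, CC(C)=CCBr
Why: The two remaining CH positions are equivalent, each flanked by two OMOM groups, so the second directed metalation and prenylation give the 2,4-diprenyl pattern.

**Step 9**
Reactants: **10**; **6**
Product: **11** (R)-1-[3,5-diprenyl-2,4,6-tris(MOMO)phenyl]-3-[3,5-bis(TBSO)phenyl]-3-(TESO)propan-1-one
Conditions: 10 with n-BuLi, TMEDA, THF, 0 °C, 1 h; then add 6, −78 → 0 °C; NH4Cl quench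
Reagents that add atoms: none (the acyl group comes from 6)
Why: Directed metalation of the last aromatic CH and addition to the Weinreb amide (via a stable chelated tetrahedral intermediate) give the ketone without over-addition; the cold conditions leave the β-stereocenter unscrambled.

**Step 10**
Reactants: **11**
Product: **12** (R)-β-hydroxy ketone with the tris-MOM A ring and bis-TBS B ring
Conditions: PPTS, MeOH/CH2Cl2 (1:1), rt, 6 h
Reagents that add atoms: none
Why: Mildly acidic methanolysis removes the TES ether selectively; the aryl MOM and aryl TBS ethers are stable at rt and the carbinol center is not touched.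

**Step 11**
Reactants: **12**
Product: **13** (R)-3-[3,5-bis(TBSO)phenyl]-3-hydroxy-1-(2,4,6-trihydroxy-3,5-diprenylphenyl)propan-1-one
Conditions: ZnBr2 (6 equiv), n-PrSH (6 equiv), CH2Cl2, 0 °C, 15 min
Reagents that add atoms: none
Why: ZnBr2/propanethiol removes MOM ethers quickly under non-protic conditions, which avoids acid-promoted cyclisation of the prenyl groups onto neighbouring phenols; aryl TBS ethers and the benzylic alcohol survive.

**Step 12**
Reactants: **13**
Product: **14** (2S)-2-[3,5-bis(TBSO)phenyl]-5,7-dihydroxy-6,8-diprenylchroman-4-one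
Conditions: PPh3, DIAD, THF (0.01 M), 0 °C → rt
Reagents that add atoms: none (Ph3P=O and the hydrazine are by-products)
Why: Intramolecular Mitsunobu etherification closes the pyranone ring by SN2 attack of an ortho-phenol on the activated benzylic alcohol, which inverts (R) to (2S). The electron-rich acylphloroglucinol ketone resists enolisation, which suppresses elimination to the chalcone, and the 4′-OH flanked by two prenyls is too hindered to compete.

**Step 13**
Reactants: **14**
Product: **15** target, (2S)-5,7,3′,5′-tetrahydroxy-6,8-diprenylflavanone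
Conditions: TBAF/AcOH (1:1), THF, 0 °C, 30 min
Reagents that add atoms: none
Why: Acetic-acid-buffered fluoride cleaves the aryl TBS ethers while staying near neutral pH, which avoids base-induced flavanone ring opening and racemisation at C2.

## Compound list
1 | 3,5-dihydroxybenzoic acid | OC(=O)c1cc(O)cc(O)c1 | starting material
2 | 3,5-bis(TBSO)benzoic acid | CC(C)(C)[Si](C)(C)Oc1cc(O[Si](C)(C)C(C)(C)C)cc(C(=O)O)c1 | intermediate
3 | methyl 3-[3,5-bis(TBSO)phenyl]-3-oxopropanoate | COC(=O)CC(=O)c1cc(O[Si](C)(C)C(C)(C)C)cc(O[Si](C)(C)C(C)(C)C)c1 | intermediate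
4 | methyl (R)-3-[3,5-bis(TBSO)phenyl]-3-hydroxypropanoate | COC(=O)C[C@@H](O)c1cc(O[Si](C)(C)C(C)(C)C)cc(O[Si](C)(C)C(C)(C)C)c1 | intermediate
5 | TES ether of 4 | COC(=O)C[C@@H](O[Si](CC)(CC)CC)c1cc(O[Si](C)(C)C(C)(C)C)cc(O[Si](C)(C)C(C)(C)C)c1 | intermediate
6 | Weinreb amide of (R)-acid | CON(C)C(=O)C[C@@H](O[Si](CC)(CC)CC)c1cc(O[Si](C)(C)C(C)(C)C)cc(O[Si](C)(C)C(C)(C)C)c1 | intermediate
7 | phloroglucinol | Oc1cc(O)cc(O)c1 | starting material
8 | 1,3,5-tris(MOMO)benzene | COCOc1cc(OCOC)cc(OCOC)c1 | intermediate
9 | 2-prenyl-1,3,5-tris(MOMO)benzene | COCOc1cc(OCOC)c(CC=C(C)C)c(OCOC)c1 | intermediate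
10 | 2,4-diprenyl-1,3,5-tris(MOMO)benzene | COCOc1c(CC=C(C)C)c(OCOC)c(CC=C(C)C)c(OCOC)c1 | intermediate
11 | (R)-ketone, fully protected | O=C(C[C@@H](O[Si](CC)(CC)CC)c1cc(O[Si](C)(C)C(C)(C)C)cc(O[Si](C)(C)C(C)(C)C)c1)c1c(OCOC)c(CC=C(C)C)c(OCOC)c(CC=C(C)C)c1OCOC | intermediate
12 | (R)-β-hydroxy ketone, tris-MOM | O=C(C[C@@H](O)c1cc(O[Si](C)(C)C(C)(C)C)cc(O[Si](C)(C)C(C)(C)C)c1)c1c(OCOC)c(CC=C(C)C)c(OCOC)c(CC=C(C)C)c1OCOC | intermediate
13 | (R)-β-hydroxy ketone, free A-ring triol | O=C(C[C@@H](O)c1cc(O[Si](C)(C)C(C)(C)C)cc(O[Si](C)(C)C(C)(C)C)c1)c1c(O)c(CC=C(C)C)c(O)c(CC=C(C)C)c1O | intermediate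
14 | (2S)-bis-TBS flavanone | CC(C)=CCc1c(O)c(CC=C(C)C)c2c(c1O)C(=O)C[C@@H](c1cc(O[Si](C)(C)C(C)(C)C)cc(O[Si](C)(C)C(C)(C)C)c1)O2 | intermediate
15 | (2S)-5,7,3′,5′-tetrahydroxy-6,8-diprenylflavanone (CID26213315) | CC(C)=CCc1c(O)c(CC=C(C)C)c2c(c1O)C(=O)C[C@@H](c1cc(O)cc(O)c1)O2 | target

## Totals
- Total steps: 13.
- Longest linear sequence: 10 steps (1 → 2 → 3 → 4 → 5 → 6 → 11 → 12 → 13 → 14 → 15, i.e. Steps 1–5 and 9–13). The A-ring branch (Steps 6–8) is 3 steps and joins at Step 9.

## Three steps most likely to fail
1. **Step 12 (Mitsunobu cyclisation).** Risks are elimination to the chalcone, partial SN1 racemisation, or intermolecular alkylation by the free 4′-OH.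
   Fallback: change the approach to a chalcone route. Prenylate phloroacetophenone directly, do a Claisen–Schmidt condensation with 3,5-bis(TBSO)benzaldehyde, and cyclise the 2′-hydroxychalcone with a chiral bifunctional (thiourea or iminophosphorane) oxa-Michael catalyst, then desilylate.
2. **Steps 7–9 (directed lithiation/prenylation and acylation of the hindered aryllithium).** Risks are allylic lithiation of the prenyl CH2, SN2′ prenylation, and poor addition to the Weinreb amide.
   Fallback: switch to Friedel–Crafts chemistry. Remove the MOM groups of 10 to give free 2,4-diprenylphloroglucinol, and acylate it with BF3·OEt2 using the (R)-β-hydroxy acid derived from 4, with the B ring kept as aryl silyl ethers.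
3. **Step 3 (KRED reduction of a lipophilic bis-TBS substrate).** Risks are low activity, low ee, or the wrong enantiomer.
   Fallback: change to metal catalysis. Hydrogenate 3 with a Noyori Ru–BINAP catalyst (H2 50 atm, MeOH, 50 °C, using the BINAP enantiomer that gives the (R)-alcohol) to give 4 directly.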